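**Analysis of the target**

The target (C22H32O4) is a labdane: a trans-fused decalin (ring A = C1–C5 and C10, ring B = C5–C10; labdane numbering, with C17 on C8, C18/C19 on C4 and C20 on C10) whose C9 carries a two-carbon tether (C11–C12) to the β-carbon C13 of a but-2-en-4-olide (C13–C16). It has three contiguous stereocentres along C10–C5–C6: the quaternary C10 (S, C20 β), C5 (S, H α, anti to C20) and C6 (R), whose acetoxy group is β and axial, syn to both C20 and the 4β-methyl group. Ring B also holds the tetrasubstituted C8=C9 alkene, whose position (not Δ7, not Δ8(17)) has to be fixed without relying on an elimination. Sensitive groups are the hindered secondary acetate (base; acid-induced loss to dienes), the butenolide (nucleophiles, hydride, base, hydrogenation) and the tetrasubstituted alkene (acid-induced migration). The difficulty lies in the quaternary C10 next to C5, which is itself flanked by the gem-dimethyl C4, and above all in the oxygen at C6, a carbon that neither the usual terpenoid feedstocks nor a polyene cyclisation activates. The feature the route exploits: in ring B the oxygen-bearing C6 and the sp2 carbon C9 are para to each other, C9 is flanked by the methyl-bearing C8 and C10, and C6 by C5 and C7. This is the substitution pattern of 2,6-dimethyl-1,4-benzoquinone, with the ring-fusion bond C5–C10 as one of its two alkenes. Ring A is then the [4+2] adduct of that alkene with a C1–C4 diene that carries both C4 methyl groups, and no protecting group is needed.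

**Retrosynthetic reasoning**

13 ⇒ 12 ⇒ 10 + 11. The last bond cut is C12–C13, between the tether and the butenolide β-carbon. Cutting here lets the lactone enter intact, as the commercial bromide 11, in the final step, so it never meets hydride, enolate or hydrogenation conditions. The forward reaction must hydroborate the vinyl group of 10 at its terminus (giving 12) without touching the tetrasubstituted alkene, and then join an sp3 boron centre to the sp2 bromide.

10 ⇒ 9. The C9–C11 bond is cut next, back to the enol triflate 9 and a vinyl nucleophile. The tetrasubstituted C8=C9 alkene is then defined by where an enol oxygen sat, not by the regiochemistry of a proton loss. The forward coupling has to work at an sp2 carbon flanked by the quaternary C10 and the methylated C8.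

9 ⇒ 8 ⇒ 7. The C9–O bond of 9 is traced to the enolate 8, and 8 to conjugate hydride addition at C7 of the enone 7. Because C10 is quaternary, the C9 carbonyl can only be enolised towards C8, so the alkene of 9 can only be Δ8(9). The forward step needs 1,4- rather than 1,2-delivery of hydride and O-sulfonylation before the enolate can do anything else.

7 ⇒ 6 ⇒ 5. The C6 stereocentre is cut back to the ene-dione 5. Its two carbonyls are not alike: C9 is flanked by the quaternary C10 and the methylated C8, C6 by two CH carbons. The forward reduction has to pick C6 and the α face; the β face is covered by C20 and the 4β-methyl group, which is exactly what the axial 6β-oxygen requires. Acetylation gives 7.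

5 ⇒ 4 ⇒ 3. In 5 the hydrogen at C5 is α to the C6 carbonyl and vinylogously acidified by the C9 carbonyl, so C5 can be equilibrated. The trans ring fusion is therefore reached by thermodynamic epimerisation of the cis isomer 4, and the cis fusion that a cycloaddition must deliver is no liability. The C2=C3 alkene of 3 is saturated on the way.

3 ⇒ 1 + 2. The key disconnection cuts C1–C10 and C4–C5, i.e. all of ring A, and leads to the quinone 1 and the diene 2, both achiral and commercial. Between them they contain all fourteen ring and methyl carbons of the decalin (C1–C10, C17–C20) and both oxygen handles (C6, C9). The forward reaction has to set the quaternary C10 in absolute terms with a chiral Lewis acid and bond the unsubstituted diene terminus to the methyl-bearing quinone carbon.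

**Alternatives that were turned down**

Alternative 1: the textbook chiral-pool route from (+)-sclareolide A1, which supplies C5, C10, the four methyl groups and C11–C12. The forward key sequence would open and dehydrate the lactone to the Δ8(9) series and oxidise allylically to the 7-oxo-Δ8 ester A2, then couple the butenolide at C12. It was turned down because the Δ8 alkene activates C7 and C11 but not C6. Moving the oxygen from C7 to C6 needs α′-oxygenation of the enone, reduction and deoxygenation at C7 next to the new C6–O bond, and inversion to the axial 6β-epimer. That is five or more redox steps for one C–O bond, with risk of β-elimination towards C5. The purchased stereocentres are the easy ones; the hard position is untouched.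

Alternative 2: a Robinson-annulation route from the (S)-Wieland–Miescher ketone A3, disconnecting ring A at C4–C5/C5–C10 by aldol logic. The forward sequence (ketal protection of C9, deconjugative gem-dimethylation at C4, Wolff–Kishner removal of the C3 carbonyl, hydroboration–oxidation of the Δ5 alkene, oxidation, deprotection) would lead to the trans-dione A4. It was turned down on step economy and on selectivity. About seven steps reach A4, which still lacks C17, carries two ketones that are both enolisable towards CH2 groups (C7 and C8) and so are harder to tell apart than those of 5, and needs a further methylation and the Δ8 adjustment. Each methyl group is installed one at a time, and the asymmetric step sets only C10.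

Alternative 3: a biomimetic cationic bicyclisation of the acyclic trienyl butenolide A5, forming C4–C5 and C9–C10 and both rings to give 13 directly. It was turned down for mechanistic reasons. The C6 acetate is allylic to the nucleophilic C5=C10 alkene, so acid would ionise it and its inductive effect would slow the first ring closure. The chair transition state would have to hold the acetate axial, syn to two methyl groups, so the 6α-epimer or no control is expected. The C6 stereocentre would have to be made enantiopure in the acyclic precursor by a separate asymmetric step. Termination by proton loss from the C8 cation gives Δ7, Δ8 and Δ8(17) isomers.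

Key step: step 1

Remark (assumption): compounds 1, 2 and 11 are taken as commercial; the (R)-diphenylprolinol-derived oxazaborolidinium catalyst is taken to leave the Si face at C10 of 1 open, and if the sense is the opposite for this quinone the equally available (S)-catalyst is used with nothing else changed.

**Route**

Step 1
Reactants: 1 2,6-dimethyl-1,4-benzoquinone; 2 4-methylpenta-1,3-diene
Product: 3 (4aR,8aS)-2,5,5,8a-tetramethyl-4a,5,8,8a-tetrahydronaphthalene-1,4-dione (cis-fused cycloadduct)
Conditions: (R)-o-tolyl-diphenylprolinol-oxazaborolidine·AlBr3 (10 mol %), 2 (3 equiv), CH2Cl2, −78 → −40 °C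
Reagents that add atoms: none
Why: This is a Lewis-acid-catalysed, asynchronous but suprafacial Diels–Alder reaction of the quinone C5=C10 bond with the diene; the closest known reaction types are the oxazaborolidinium-catalysed enantioselective Diels–Alder reaction of methyl-substituted benzoquinones and the Lewis-acid-promoted cycloaddition of 4-methylpenta-1,3-diene to enones, which gives 2,2-dimethylcyclohex-3-enyl ketones with the same orientation. The boron cation should bind the C6 carbonyl, the only one flanked by two C–H groups, which raises the LUMO coefficient at the β-carbons C10 and C8. The unsubstituted diene terminus C1 (largest HOMO coefficient, since both methyl groups sit on C4) should bond to C10 first and the dimethylated terminus C4 should close onto C5, so ring A is closed in an intermolecular [4+2] mode that forms C1–C10 and C4–C5. The reverse orientation would have to join the two fully substituted carbons C4 and C10 and is disfavoured sterically as well as electronically. C10 is set by the catalyst, which should leave only the Si face at C10 open; C5 follows from suprafacial addition (H-5 cis to C20) and is corrected in step 2. The two quinone alkenes are homotopic, so no site selectivity is needed, and the aprotic catalyst at low temperature is chosen to keep the diene from cationic oligomerisation. One operation should thus deliver ring A, the quaternary stereocentre, all four methyl groups and both oxygen handles of ring B.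

Step 2
Reactants: 3
Product: 5 (4aS,8aS)-2,5,5,8a-tetramethyl-4a,5,6,7,8,8a-hexahydronaphthalene-1,4-dione (trans-fused ene-dione), via cis-fused dihydro-enedione 4 (not isolated)
Conditions: H2 (3 atm), RhCl(PPh3)3 (5 mol %), PhMe, rt; then DBU (0.3 equiv), Ar, rt
Reagents that add atoms: none
Why: Homogeneous Rh-catalysed hydrogenation should take the cis-disubstituted C2=C3 alkene and leave the trisubstituted, electron-poor C7=C8 alkene; DBU then equilibrates C5 through the extended dienolate to the trans-fused isomer (thermodynamic epimerisation), while the quaternary C10 can neither epimerise nor allow aromatisation.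

Step 3
Reactants: 5
Product: 6 (4R,4aS,8aS)-4-hydroxy-2,5,5,8a-tetramethyl-4a,5,6,7,8,8a-hexahydronaphthalen-1(4H)-one (6β-hydroxy enone)
Conditions: NaBH4 (0.6 equiv), CeCl3·7H2O (1.1 equiv), MeOH–CH2Cl2 (1:1), −78 °C
Reagents that add atoms: none
Why: Luche 1,2-reduction should pick the C6 carbonyl (flanked by two CH carbons) over the C9 carbonyl (flanked by the quaternary C10 and the methylated C8); hydride should enter from the α face because C20 and the 4β-methyl group cover the β face, which gives the axial 6β-alcohol (C6 R).

Step 4
Reactants: 6
Product: 7 (1R,4aS,8aS)-3,4a,8,8-tetramethyl-4-oxo-1,4,4a,5,6,7,8,8a-octahydronaphthalen-1-yl acetate (6β-acetoxy enone)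
Conditions: Ac2O (5 equiv), DMAP (0.3 equiv), pyridine, 50 °C
Reagents that add atoms: acetic anhydride CC(=O)OC(C)=O
Why: DMAP-catalysed acylation of the axial, doubly syn-axially hindered alcohol under mildly forcing conditions; no stereocentre is touched.

Step 5
Reactants: 7
Product: 9 (1R,4aS,8aS)-3,4a,8,8-tetramethyl-4-{[(trifluoromethyl)sulfonyl]oxy}-1,2,4a,5,6,7,8,8a-octahydronaphthalen-1-yl acetate (enol triflate), via lithium enolate 8 (not isolated)
Conditions: L-Selectride (1.1 equiv), THF, −78 °C; then N-(5-chloropyridin-2-yl)triflimide (1.3 equiv), −78 → 0 °C; sat. aq NH4Cl work-up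
Reagents that add atoms: N-(5-chloropyridin-2-yl)-1,1,1-trifluoro-N-[(trifluoromethyl)sulfonyl]methanesulfonamide O=S(=O)(N(c1ccc(Cl)cn1)S(=O)(=O)C(F)(F)F)C(F)(F)F
Why: Conjugate reduction and enolate triflation of an α-methyl cyclohexenone: 1,2-attack at C9 is blocked by the quaternary C10, so hydride should add to the unsubstituted β-carbon C7, and O-sulfonylation of the regiodefined enolate fixes the tetrasubstituted C8=C9 alkene; the acetate on C6 is γ to the enolate carbon and cannot be eliminated.

Step 6
Reactants: 9
Product: 10 (1R,4aS,8aS)-4-ethenyl-3,4a,8,8-tetramethyl-1,2,4a,5,6,7,8,8a-octahydronaphthalen-1-yl acetate (9-vinyl diene)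
Conditions: Bu3SnCH=CH2 (1.5 equiv), Pd(PPh3)4 (5 mol %), LiCl (3 equiv), THF, 65 °C
Reagents that add atoms: tributyl(vinyl)stannane C=C[Sn](CCCC)(CCCC)CCCC
Why: Stille coupling of a hindered cyclohexenyl triflate under neutral conditions that spare the acetate, which is now homoallylic and cannot ionise to a π-allyl complex; LiCl assists transmetallation.

Step 7
Reactants: 10; 11 4-bromofuran-2(5H)-one
Product: 13 (1R,4aS,8aS)-3,4a,8,8-tetramethyl-4-[2-(5-oxo-2,5-dihydrofuran-3-yl)ethyl]-1,2,4a,5,6,7,8,8a-octahydronaphthalen-1-yl acetate (6β-acetoxylabda-8,13-dien-15,16-olide, the target), via B-alkyl-9-BBN adduct 12 (not isolated)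
Conditions: 9-BBN (1.3 equiv), THF, 0 °C → rt; then 11 (1.5 equiv), PdCl2(dppf) (5 mol %), AsPh3 (10 mol %), K3PO4 (3 M aq, 3 equiv), DMF, rt
Reagents that add atoms: none
Why: 9-BBN should hydroborate only the monosubstituted alkene, with boron at the terminus C12 (the tetrasubstituted alkene is inert), and B-alkyl Suzuki–Miyaura coupling with the β-bromo butenolide, a vinylogous acyl bromide that adds quickly to Pd(0), forms C12–C13 at room temperature without a new stereocentre.

**Compound list**

1 | 2,6-dimethyl-1,4-benzoquinone | CC1=CC(=O)C=C(C)C1=O | starting material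
2 | 4-methylpenta-1,3-diene | CC(C)=CC=C | starting material
3 | (4aR,8aS)-2,5,5,8a-tetramethyl-4a,5,8,8a-tetrahydronaphthalene-1,4-dione | O=C1C=C(C)C(=O)[C@@]2(C)CC=CC(C)(C)[C@@H]12 | intermediate
4 | (4aR,8aS)-2,5,5,8a-tetramethyl-4a,5,6,7,8,8a-hexahydronaphthalene-1,4-dione (cis-fused) | O=C1C=C(C)C(=O)[C@@]2(C)CCCC(C)(C)[C@@H]12 | intermediate (not isolated)
5 | (4aS,8aS)-2,5,5,8a-tetramethyl-4a,5,6,7,8,8a-hexahydronaphthalene-1,4-dione (trans-fused) | O=C1C=C(C)C(=O)[C@@]2(C)CCCC(C)(C)[C@H]12 | intermediate
6 | (4R,4aS,8aS)-4-hydroxy-2,5,5,8a-tetramethyl-4a,5,6,7,8,8a-hexahydronaphthalen-1(4H)-one | O[C@@H]1C=C(C)C(=O)[C@@]2(C)CCCC(C)(C)[C@H]12 | intermediate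
7 | (1R,4aS,8aS)-3,4a,8,8-tetramethyl-4-oxo-1,4,4a,5,6,7,8,8a-octahydronaphthalen-1-yl acetate | CC(=O)O[C@@H]1C=C(C)C(=O)[C@@]2(C)CCCC(C)(C)[C@H]12 | intermediate
8 | lithium (4R,4aS,8aS)-4-acetoxy-2,5,5,8a-tetramethyl-3,4,4a,5,6,7,8,8a-octahydronaphthalen-1-olate | CC(=O)O[C@@H]1CC(C)=C(O[Li])[C@@]2(C)CCCC(C)(C)[C@H]12 | intermediate (not isolated)
9 | (1R,4aS,8aS)-3,4a,8,8-tetramethyl-4-{[(trifluoromethyl)sulfonyl]oxy}-1,2,4a,5,6,7,8,8a-octahydronaphthalen-1-yl acetate | CC(=O)O[C@@H]1CC(C)=C(OS(=O)(=O)C(F)(F)F)[C@@]2(C)CCCC(C)(C)[C@H]12 | intermediate
10 | (1R,4aS,8aS)-4-ethenyl-3,4a,8,8-tetramethyl-1,2,4a,5,6,7,8,8a-octahydronaphthalen-1-yl acetate | CC(=O)O[C@@H]1CC(C)=C(C=C)[C@@]2(C)CCCC(C)(C)[C@H]12 | intermediate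
11 | 4-bromofuran-2(5H)-one | BrC1=CC(=O)OC1 | starting material
12 | (1R,4aS,8aS)-4-[2-(9-borabicyclo[3.3.1]nonan-9-yl)ethyl]-3,4a,8,8-tetramethyl-1,2,4a,5,6,7,8,8a-octahydronaphthalen-1-yl acetate | CC(=O)O[C@@H]1CC(C)=C(CCB2C3CCCC2CCC3)[C@@]2(C)CCCC(C)(C)[C@H]12 | intermediate (not isolated)
13 | (1R,4aS,8aS)-3,4a,8,8-tetramethyl-4-[2-(5-oxo-2,5-dihydrofuran-3-yl)ethyl]-1,2,4a,5,6,7,8,8a-octahydronaphthalen-1-yl acetate (6β-acetoxylabda-8,13-dien-15,16-olide) | CC(=O)O[C@@H]1CC(C)=C(CCC2=CC(=O)OC2)[C@@]2(C)CCCC(C)(C)[C@H]12 | target

**Step count and least certain steps**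

Total step count: 7. Longest linear sequence: 7 steps (1 and 2 to 13); 11 is used as purchased.

Step 1 (key step). The methyl group that is cis on C4 of the diene disfavours the s-cis conformer. The cycloaddition may therefore be slow enough that acid-induced oligomerisation of the diene, or stepwise closure through the quinone oxygen, competes. A late, asynchronous transition state may also lower the facial discrimination by the catalyst. Fallback: setting out from 1 and 2, the cycloaddition is run without any acid under hyperbaric conditions (12–15 kbar, CH2Cl2, rt), where no cationic pathway exists and steric retardation is overcome. This should give the racemate, i.e. 3 together with its antipode, the (4aS,8aR)-cycloadduct F1. The conditions of step 2 take the mixture through 4 and its antipode, the (4aS,8aR)-cis-dihydro-enedione F2 (not isolated), to 5 and its antipode, the (4aR,8aR)-trans-enedione F3. Preparative chromatography on a chiral stationary phase then separates 5 from F3, and the route is rejoined at 5. The absolute configuration then rests on resolution instead of catalysis.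

Step 2. Competing hydrogen uptake at the electron-poor C7=C8 alkene would destroy the handle for step 5. Fallback: setting out from 3, the hydrogenation is deferred. DBU epimerisation first gives the trans-fused Δ2-enedione F4, Luche reduction gives the Δ2-hydroxy enone F5, and acetylation gives the Δ2-acetoxy enone F6. Hydrogenation with the same rhodium catalyst then meets only an ordinary α-methyl enone as the second alkene, and the route is rejoined at 7. Should the cis isomer persist after equilibration in the main route, it can be separated and resubmitted, since the process is an equilibrium.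

Step 3. Loss of site selectivity between the two carbonyls (hydride also reaching C9, or over-reduction to the diol) is the main risk; attack from the β face is less likely. Fallback: setting out from 5, the carbonyls are told apart by conjugate addition instead of 1,2-addition. L-Selectride should add hydride to C7, the only unsubstituted alkene carbon, to give the lithium enolate F7 (not isolated), which is trapped with the same triflimide as the keto triflate F8. NaBH4 then reduces the only remaining ketone from the α face to the hydroxy triflate F9, and acetylation rejoins the route at 9.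

Step 5. Competing 1,2-reduction, or acetyl or proton transfer within the enolate before O-sulfonylation, would erode the yield of the triflate. Fallback: setting out from 7, a neutral rhodium-catalysed 1,4-hydrosilylation (Et3SiH, RhCl(PPh3)3 cat., PhH, 60 °C) gives the isolable triethylsilyl enol ether F10. Fluoride-triggered triflation (CsF, PhNTf2, DME, rt) releases the enolate only in the presence of excess triflating agent, and the route is rejoined at 9.

Step 7. Slow transmetallation of the hindered homoallylic borane would allow protodeboronation, and the aqueous base may degrade the bromobutenolide or cleave the acetate. Fallback: setting out from 10, borane 12 is oxidised (NaBO3·4H2O, THF–H2O, rt) to the primary alcohol F11. Iodination (I2, PPh3, imidazole, CH2Cl2) gives the primary iodide F12. Zinc insertion (Zn dust, LiCl, THF) gives the alkylzinc iodide F13 (not isolated), and a base-free Negishi coupling with 11 (Pd(PPh3)4, THF, rt) rejoins the route at 13.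

**Further compounds**

F1 | step 1 | (4aS,8aR)-2,5,5,8a-tetramethyl-4a,5,8,8a-tetrahydronaphthalene-1,4-dione (antipode of 3) | O=C1C=C(C)C(=O)[C@]2(C)CC=CC(C)(C)[C@H]12
F2 | step 1 | (4aS,8aR)-2,5,5,8a-tetramethyl-4a,5,6,7,8,8a-hexahydronaphthalene-1,4-dione (antipode of 4) | O=C1C=C(C)C(=O)[C@]2(C)CCCC(C)(C)[C@H]12
F3 | step 1 | (4aR,8aR)-2,5,5,8a-tetramethyl-4a,5,6,7,8,8a-hexahydronaphthalene-1,4-dione (antipode of 5) | O=C1C=C(C)C(=O)[C@]2(C)CCCC(C)(C)[C@@H]12
F4 | step 2 | (4aS,8aS)-2,5,5,8a-tetramethyl-4a,5,8,8a-tetrahydronaphthalene-1,4-dione | O=C1C=C(C)C(=O)[C@@]2(C)CC=CC(C)(C)[C@H]12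
F5 | step 2 | (4R,4aS,8aS)-4-hydroxy-2,5,5,8a-tetramethyl-4a,5,8,8a-tetrahydronaphthalen-1(4H)-one | O[C@@H]1C=C(C)C(=O)[C@@]2(C)CC=CC(C)(C)[C@H]12
F6 | step 2 | (1R,4aS,8aS)-3,4a,8,8-tetramethyl-4-oxo-1,4,4a,5,8,8a-hexahydronaphthalen-1-yl acetate | CC(=O)O[C@@H]1C=C(C)C(=O)[C@@]2(C)CC=CC(C)(C)[C@H]12
F7 | step 3 | lithium (4aS,8aS)-2,5,5,8a-tetramethyl-4-oxo-3,4,4a,5,6,7,8,8a-octahydronaphthalen-1-olate | O=C1CC(C)=C(O[Li])[C@@]2(C)CCCC(C)(C)[C@H]12
F8 | step 3 | (4aS,8aS)-2,5,5,8a-tetramethyl-4-oxo-3,4,4a,5,6,7,8,8a-octahydronaphthalen-1-yl trifluoromethanesulfonate | O=C1CC(C)=C(OS(=O)(=O)C(F)(F)F)[C@@]2(C)CCCC(C)(C)[C@H]12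
F9 | step 3 | (4R,4aS,8aS)-4-hydroxy-2,5,5,8a-tetramethyl-3,4,4a,5,6,7,8,8a-octahydronaphthalen-1-yl trifluoromethanesulfonate | O[C@@H]1CC(C)=C(OS(=O)(=O)C(F)(F)F)[C@@]2(C)CCCC(C)(C)[C@H]12
F10 | step 5 | (1R,4aS,8aS)-3,4a,8,8-tetramethyl-4-[(triethylsilyl)oxy]-1,2,4a,5,6,7,8,8a-octahydronaphthalen-1-yl acetate | CC(=O)O[C@@H]1CC(C)=C(O[Si](CC)(CC)CC)[C@@]2(C)CCCC(C)(C)[C@H]12
F11 | step 7 | (1R,4aS,8aS)-4-(2-hydroxyethyl)-3,4a,8,8-tetramethyl-1,2,4a,5,6,7,8,8a-octahydronaphthalen-1-yl acetate | CC(=O)O[C@@H]1CC(C)=C(CCO)[C@@]2(C)CCCC(C)(C)[C@H]12
F12 | step 7 | (1R,4aS,8aS)-4-(2-iodoethyl)-3,4a,8,8-tetramethyl-1,2,4a,5,6,7,8,8a-octahydronaphthalen-1-yl acetate | CC(=O)O[C@@H]1CC(C)=C(CCI)[C@@]2(C)CCCC(C)(C)[C@H]12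
F13 | step 7 | {2-[(4R,4aS,8aS)-4-acetoxy-2,5,5,8a-tetramethyl-3,4,4a,5,6,7,8,8a-octahydronaphthalen-1-yl]ethyl}zinc iodide | CC(=O)O[C@@H]1CC(C)=C(CC[Zn]I)[C@@]2(C)CCCC(C)(C)[C@H]12
A1 | alternative 1 | (+)-sclareolide, (3aR,5aS,9aS,9bR)-3a,6,6,9a-tetramethyldecahydronaphtho[2,1-b]furan-2(1H)-one | C1C[C@@]3(C)OC(=O)C[C@@H]3[C@@]2(C)CCCC(C)(C)[C@H]12
A2 | alternative 1 | methyl (5S,10S)-7-oxo-13,14,15,16-tetranorlabd-8-en-12-oate | C1C(=O)C(C)=C(CC(=O)OC)[C@@]2(C)CCCC(C)(C)[C@H]12
A3 | alternative 2 | (S)-Wieland–Miescher ketone, (S)-8a-methyl-3,4,8,8a-tetrahydronaphthalene-1,6(2H,7H)-dione | C1CCC(=O)[C@@]2(C)CCC(=O)C=C12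
A4 | alternative 2 | (4aS,8aS)-5,5,8a-trimethyloctahydronaphthalene-1,4-dione | O=C1CCC(=O)[C@@]2(C)CCCC(C)(C)[C@H]12
A5 | alternative 3 | 4-[(3E,6R,7E)-6-acetoxy-4,8,12-trimethyltrideca-3,7,11-trien-1-yl]furan-2(5H)-one | CC(C)=CCC/C(C)=C/[C@H](OC(C)=O)C/C(C)=C/CCC1=CC(=O)OC1
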